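The readings were generated by integration for an exercise; the scatter is artificial.

**The constant.** The constant to read from these runs is a concentration. Za, the substrate, gives Zh and Zj in a closed isothermal flask that also holds Zc, Zd and Zg, and the new flask has a Zc charge between those of the two earlier runs.

| flask | Za | Zc | Zd | Zg | remark | time |
|---|---|---|---|---|---|---|
| north | 0.050 M | 0.045 M | 0.10 M | 0.015 M | run made earlier |  |
| east | 0.050 M | 0.18 M | 0.10 M | 0.015 M | run made earlier |  |
| flask | 0.050 M | 0.0900 M | 0.100 M | 0.0150 M |  | 2.5 min |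

| run | time / min | Zj / % | Zh / % | Za / % |
|---|---|---|---|---|
| north | 0.250 | 9.9 | 8.8 | 39.8 |
| north | 0.417 | 15.8 | 14.3 | 20.5 |
| north | 0.667 | 16.8 | 20.2 | 8.5 |
| north | 1.00 | 18.2 | 21.8 | 1.3 |
| north | 2.00 | 18.2 | 23.5 | 0.5 |
| north | 3.00 | 19.0 | 23.6 | 0 |
| east | 0.500 | 11.3 | 43.0 | 15.9 |
| east | 1.00 | 11.6 | 53.0 | 2.5 |
| east | 1.50 | 11.7 | 54.7 | 0.4 |
| east | 2.00 | 12.6 | 54.0 | 0.3 |
| east | 2.50 | 11.7 | 54.9 | 0.1 |
| east | 3.00 | 11.3 | 55.5 | 0 |

(each reading ± 0.5 percentage points)

- the earlier runs were read with a standard deviation of 0.5 percentage points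

- ratio of Zj to Zh at 2.5 s
- ratio of Zj to Zh at 2.5 min
- which of Zj and Zh there is more of at 2.5 min

**Two ways.** Multiply the ratio of Zj to Zh at the last reading by the Zc charge. North gives 0.0362 M and east gives 0.0366 M, from charges a factor 4.00 apart. Their mean, 0.0364 M, carries the scatter of the readings and is K, the crossing concentration: the Zc charge at which this reckoning puts Zj equal to Zh at the end, with Za, Zd and Zg charged as in these runs, a selectivity factor written as a concentration. Dividing by this flask's charge, north predicts 0.402 and east 0.407, and I commit to 0.404. The charge 0.0900 M stands above K, so Zh should lead.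

**Early readings.** The same product from the first readings is 0.0506 M in north and 0.0473 M in east, both more than K. So K describes the end of a run, and I don't carry it to 2.5 s. For that time I expect this flask's ratio to exceed 0.526.

**The forecast.** It gave a ratio of Zj to Zh of 0.9 at 2.5 s, within 0.5 to 2.5, and 0.41 at 2.5 min, within 0.36 to 0.47, with Zh ahead. Its late figure rests on an end ratio of Zh to Zj “close to proportional to Zc”.

**The result.** The flask gives 0.965 at 2.5 s and 0.415 at 2.5 min, with Zh ahead, 37.6 % against 15.6 % of Zj, both in percent of the Za charged.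

    2 Zd → Zf (k = 0.640 L mol⁻¹ s⁻¹)
    Zd + Zb → Zj (k = 0.960 L mol⁻¹ s⁻¹)
    Zh → Zm (k = 1.10 × 10⁻⁵ s⁻¹)
    Zb + Zg → Zk (k = 0.0210 L mol⁻¹ s⁻¹)
    Za → Zb (k = 0.0610 s⁻¹)
    Zc + Zb → Zh (k = 0.920 L mol⁻¹ s⁻¹)
    Zb → Ze (k = 0.0910 s⁻¹)

**Next flask.** Turned back, this flask's ratio gives K as 0.0374 M, and its Zc charge stands a factor 2.41 above that. The neighbouring flask, charged with 0.15 M of Zc and otherwise the same, is reckoned from the earlier K at 0.243. It gives 0.258 at 2.5 min, with Zh at 50.4 % of the Za charged, more than the 36.4 % of Ze.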